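The readings stem from a simulated flask for an exercise, noise included.

A one-step world, with Q turning L into E and nothing else touching Q, has E climbing towards all of the L charged, and Saturday's run looks like that world, reaching 92.0% at 60.0 s. Thursday's flask does not: it reads 10.3% at 20.0 s and 12.4% at 80.0 s.

in all of them: L 0.20 M; Q 0.01 mol%

|  | D | temperature | remark | time |
|---|---|---|---|---|
| Thursday's | 22 µM | 20 °C | the very flask that is asked about, followed so far |  |
| Saturday's | 11 µM | 26 °C | run made earlier |  |
| flask | 22 µM | 20 °C |  | 2.0 min |

| run | time / s | E / % |
|---|---|---|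
| Thursday's | 20.0 | 10.3 |
| Thursday's | 40.0 | 11.5 |
| Thursday's | 50.0 | 11.4 |
| Thursday's | 80.0 | 12.4 |
| Saturday's | 30.0 | 63.1 |
| Saturday's | 60.0 | 92.0 |
| Saturday's | 90.0 | 98.8 |
| Saturday's | 120 | 100.5 |

(readings scatter by 0.5 percentage points)

- autumn: at 2.0 min add Q, 50.0% of the amount charged, then wait 1.0 min
- spring: at 2.0 min raise the temperature by 10 K, then wait 1.0 min
- winter: change nothing and wait 1.0 min more
- summer: at 2.0 min take out 90% of the E then present, then wait 1.0 min

- E, in percent of the L first charged, at 2.0 min
- the option that brings most further E ("none" if no option brings more than 2 percentage points) (autumn / spring / winter / summer / none)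
- E present, with what was taken out counted in, in percent of the L first charged, after spring
- E present, with what was taken out counted in, in percent of the L first charged, after summer

- E taken out counts as made
- steps under discussion: Q -> X; Q + D -> Z; L + Q -> E + Q; Q <-> J
- additions bring no volume worth counting

Both runs charge [Q] = 20.0 µM, so the first estimate is a subtraction, reckoned on one D removing one Q by Q + D → Z. Thursday's [D] charged minus [Q] charged is 2.00 µM, the titration margin, and it is positive, so Q is the limiting reagent of that step and D stands over it; Saturday's margin is −9.00 µM, so 9.00 µM of Q stays at work.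

Those Q made 63.1% of the L in 30.0 s at 26 °C, about 467 /s per Q, a figure carried unchanged to Thursday's 20 °C for this estimate. Thursday's plateau, the mean of the latest 3 readings, is 11.8%, or 1180 turnovers per Q, hence a working time of 2.52 s per Q. That is far shorter than 2.0 min, so this reckoning commits Thursday's flask to 11.8% at 2.0 min, and to the same figure after winter, spring and summer. Autumn's 10.0 µM of Q meets the 2.00 µM of D and leaves 8.00 µM at work, close to Saturday's 9.00 µM, so autumn is the choice.

The weak link is the plateau, since the estimated 2.52 s ends before 20.0 s, yet the mean stands 1.5 percentage points above that first reading, so some reserve, perhaps J, may still feed Q. From 40.0 s to 80.0 s the rise is 0.9 points, against 0.71 points of scatter on a difference. Held straight, that slope brings 1.4 points in 1.0 min, less than 2 points, so winter stays under the mark of a useful gain.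

The forecast gives 12.5%, higher than this plateau, with 12.6% after spring, 12.5% after summer and autumn as best, on the ground that “no live enzyme remains, so almost nothing more forms”.

Thursday's flask gives 11.7%, 11.7% after spring and 11.7% after summer; autumn is best, with 80 points against 0.022 points for winter.

    Q → X (k = 5.57 × 10⁻⁴ /s, Ea = 221 kJ/mol)
    Q + D → Z (k = 61000 /M/s, Ea = 32.0 kJ/mol)
    L + Q → E + Q, rate k3*[L]*[Q]/(1 + ([L]/Km3)) (0.0649 M, k = 12400 /M/s, Ea = 9.00 kJ/mol)
    Q ⇌ J (K = 0.358, k = 0.0151 /s, Ea = 87.0 kJ/mol, ΔH = −18.0 kJ/mol)
    (constants at 20 °C)

By 0.200 min, Q + D → Z had run alongside L + Q → E + Q in Thursday's flask, with Z at 95.9% of the catalyst, Q at 2.24%, J at 1.73% and E at 10.1%. By 2.00 min, Q in that flask had fallen to 0.0151% and J to 0.0372% while E crept to 11.7%, and D stood at 2.03 µM, close to the margin of 2.00 µM. The neighbour with 8.80 µM of D has a margin of −11.2 µM, which by the subtraction leaves 56.0% of the catalyst free of D. At 2.00 min that neighbour holds Q, J and X together at 56.0%, Z at 44.0% and E at >99.9%.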